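**Plan**

1. Numbering follows the labdanes: ring B is C5–C10, the lactone C2(=O)–O–C8 spans C10 and C8, the acid C3 sits on C4, and the side chain is C9–C11–C12–C13(C16)(OH)–C14=C15.
2. The retrosynthesis first cuts the lactone O–C8 bond (iodolactonisation of a C8=C17 alkene) and takes the C13 vinyl carbinol back through an E-allylic alcohol to a methyl ketone. It then cuts C8–C9 and C11–C12 together: the ring carbinol carbon C8 and the chain carbinol carbon C13 stand 1,5 through C9, C11 and C12, the pattern left by enol–alkene photocycloaddition of a 1,3-diketone and retro-aldol opening.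
3. Earlier cuts are C12–C13 and C7–C8 (acylated acetylide), C10–C1 and C10–CH3 (lactone enolate alkylations) and C4–C5 (Mukaiyama–Michael addition).
4. Forward, the C5–C10 pair is built on a δ-lactone, which is opened to the vinyl/1,3-diketone chain; ring B closes in step 10 and the bridging lactone in step 15; there is no other ring.
5. Stereocentres: C5 by catalyst control (step 2), C10 by trans alkylation (step 4), C9 by equilibration (step 10), C8 by delivery of oxygen from the C10 arm (step 15), C13 by Sharpless epoxidation with D-(−)-tartrate (step 18, unveiled in step 20).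

Key step: step 10

Remark: ketene acetal 3 is assumed not to be purchasable and is made in step 1; both esters stay tert-butyl until step 14 because the alkoxides formed at C9 and C7 in steps 5 and 6 would lactonise onto less hindered esters.
Assumption: in steps 2 and 18 the catalyst enantiomer used is the one that gives the configuration drawn.

**Route**

Step 1
Reactants: 1 tert-butyl 2-methylpropanoate
Product: 3 1-tert-butoxy-2-methyl-1-(trimethylsilyloxy)prop-1-ene, via lithium enolate 2 (not isolated)
Conditions: LiN(i-Pr)2, THF, −78 °C; Me3SiCl, −78 °C → rt; distillation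
Reagents that add atoms: chlorotrimethylsilane, C[Si](C)(C)Cl
Why: O-silylation of the lithium ester enolate should give the tetrasubstituted silyl ketene acetal, which has no double-bond isomers (silyl ketene acetal formation).

Step 2
Reactants: 3 1-tert-butoxy-2-methyl-1-(trimethylsilyloxy)prop-1-ene; 4 5,6-dihydro-2H-pyran-2-one
Product: 6 tert-butyl 2-methyl-2-[(4S)-2-oxooxan-4-yl]propanoate, via silyl ketene acetal adduct 5 (not isolated)
Conditions: chiral imidodiphosphorimidate (IDPi) acid (2 mol %, enantiomer giving 4S), toluene, −60 °C; then H2O, NaHCO3, THF, 0 °C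
Reagents that add atoms: none
Why: Proposed new method: the ketene acetal silylates the chiral acid to a silylium ion pair that activates the lactone carbonyl, the nucleophile then adds to C5 inside the chiral anion pocket with silyl transfer to the lactone enolate oxygen, and hydrolysis gives 6 with C5 set by the catalyst (Mukaiyama–Michael addition); the closest known reactions are the same silylium counteranion catalysis with acyclic α,β-unsaturated methyl esters and oxazaborolidinium-catalysed additions of this ketene acetal class to cyclic enones.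

Step 3
Reactants: 6 tert-butyl 2-methyl-2-[(4S)-2-oxooxan-4-yl]propanoate
Product: 8 tert-butyl 2-methyl-2-[(3R,4S)-3-methyl-2-oxooxan-4-yl]propanoate, via lithium enolate 7 (not isolated)
Conditions: LiN(i-Pr)2, THF, −78 °C; MeI, −78 → −40 °C
Reagents that add atoms: iodomethane, CI
Why: Alkylation of the lactone enolate should place the methyl group trans to the C5 substituent, although this C10 configuration is erased in the next step (enolate alkylation).

Step 4
Reactants: 8 tert-butyl 2-methyl-2-[(3R,4S)-3-methyl-2-oxooxan-4-yl]propanoate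
Product: 10 tert-butyl 2-[(3R,4R)-3-(2-tert-butoxy-2-oxoethyl)-3-methyl-2-oxooxan-4-yl]-2-methylpropanoate, via lithium enolate 9 (not isolated)
Conditions: LiN(i-Pr)2, THF/DMPU, −78 °C; BrCH2CO2t-Bu, −78 → −30 °C
Reagents that add atoms: tert-butyl bromoacetate, CC(C)(C)OC(=O)CBr
Why: The tetrasubstituted enolate should be attacked on the face opposite the bulky C5 substituent, so the acetate arm ends trans and the methyl cis to it, which is the C10 configuration of the target (diastereoselective lactone enolate alkylation).

Step 5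
Reactants: 10 tert-butyl 2-[(3R,4R)-3-(2-tert-butoxy-2-oxoethyl)-3-methyl-2-oxooxan-4-yl]-2-methylpropanoate
Product: 11 lactol of 10 (2-hydroxyoxane, both C9 epimers)
Conditions: i-Bu2AlH (1.1 equiv), CH2Cl2, −78 °C; aq. KNaC4H4O6
Reagents that add atoms: none
Why: The lactone should be reduced to the lactol at −78 °C well before either tert-butyl ester reacts (partial lactone reduction).

Step 6
Reactants: 11 lactol of 10
Product: 12 di-tert-butyl (3S,4S)-3-ethenyl-4-(2-hydroxyethyl)-3,5,5-trimethylhexanedioate
Conditions: Ph3PCH3Br, KOt-Bu, THF, 0 → 40 °C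
Reagents that add atoms: methyltriphenylphosphonium bromide, C[P+](c1ccccc1)(c1ccccc1)c1ccccc1.[Br-]
Why: Methylenation of the open hydroxy-aldehyde form gives the C9=C11 vinyl group and frees the C7 alcohol, and the tert-butyl esters should resist the alkoxides present (Wittig reaction).

Step 7
Reactants: 12 di-tert-butyl (3S,4S)-3-ethenyl-4-(2-hydroxyethyl)-3,5,5-trimethylhexanedioate
Product: 13 di-tert-butyl (3S,4S)-3-ethenyl-4-(2-iodoethyl)-3,5,5-trimethylhexanedioate
Conditions: I2, PPh3, imidazole, CH2Cl2, 0 °C → rt
Reagents that add atoms: iodine, II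
Why: The unhindered primary alcohol should be converted cleanly to the iodide through its alkoxyphosphonium salt (Appel reaction).

Step 8
Reactants: 13 di-tert-butyl (3S,4S)-3-ethenyl-4-(2-iodoethyl)-3,5,5-trimethylhexanedioate
Product: 14 di-tert-butyl (3S,4S)-4-(but-3-yn-1-yl)-3-ethenyl-3,5,5-trimethylhexanedioate
Conditions: LiC≡CH·H2NCH2CH2NH2, DMSO, 15 °C
Reagents that add atoms: lithium acetylide–ethylenediamine complex, [Li+].[C-]#C.NCCN
Why: SN2 displacement of the primary iodide adds C8 and C12 without a radical or organometallic at C7 that could cyclise onto the vinyl group, and the acetylide is a weaker base than the tert-butyl ester enolate (acetylide alkylation).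

Step 9
Reactants: 14 di-tert-butyl (3S,4S)-4-(but-3-yn-1-yl)-3-ethenyl-3,5,5-trimethylhexanedioate
Product: 17 di-tert-butyl (3S,4S)-4-(3,5-dioxohexyl)-3-ethenyl-3,5,5-trimethylhexanedioate, via ynone 15 (not isolated), via enaminone 16 (not isolated)
Conditions: AcCl, PdCl2(PPh3)2 (2 mol %), CuI (4 mol %), Et3N (1.1 equiv), THF, rt; then pyrrolidine, rt; then AcOH/H2O, rt
Reagents that add atoms: acetyl chloride, CC(Cl)=O; water, O
Why: Acyl Sonogashira coupling gives the ynone, the amine adds at C8 in conjugate fashion and hydrolysis of the vinylogous amide leaves oxygen at C8 only, so the 1,3-diketone should form without regioisomers (ynone hydration through an enaminone).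

Step 10
Reactants: 17 di-tert-butyl (3S,4S)-4-(3,5-dioxohexyl)-3-ethenyl-3,5,5-trimethylhexanedioate
Product: 19 tert-butyl 2-[(1S,2R,3S)-2-(2-tert-butoxy-2-oxoethyl)-2-methyl-4-oxo-3-(3-oxobutyl)cyclohexyl]-2-methylpropanoate, via cyclobutanol photoadduct 18 (not isolated)
Conditions: hν (medium-pressure Hg lamp, Pyrex, λ > 290 nm), degassed cyclohexane (0.01 M), rt, stopped at full conversion; then DBU (0.1 equiv), CH2Cl2, 0 °C
Reagents that add atoms: none
Why: Excitation of the hydrogen-bonded enol of 17 should lead, through its triplet and a 1,4-biradical, to the cis-fused cyclobutanol 18 by bonding C8 to the internal vinyl carbon C9 and C12 to the terminal carbon C11; 18 is a strained β-hydroxy ketone and opens by retro-aldol cleavage of C8–C12 to the ring-B ketone with the 3-oxobutyl chain on C9. The closest known reaction type is the intramolecular de Mayo reaction of enolised 1,3-diketones carrying a tethered alkene. Ring B closes in the straight sense, the first bond C8–C9 making a six-membered ring through the four-atom tether C7–C6–C5–C10. The only new stereocentre that survives is C9; it lies α to the C8 ketone and is equilibrated with DBU to the epimer with the side chain equatorial, cis to the C10 methyl and the C5 substituent, the chair being locked by the equatorial C5 group. The step needs a choice between the two enol forms and between straight and crossed addition, and the tether length secures both, because every alternative would close a seven- or eight-membered ring.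

Step 11
Reactants: 19 ring-B diketone
Product: 20 ethyl (2E)-5-[(1S,2R,3S)-2-(2-tert-butoxy-2-oxoethyl)-3-(1-tert-butoxy-2-methyl-1-oxopropan-2-yl)-2-methyl-6-oxocyclohexyl]-3-methylpent-2-enoate
Conditions: (EtO)2P(O)CH2CO2Et, NaH, THF, 0 °C → rt; chromatography to remove the Z isomer
Reagents that add atoms: triethyl phosphonoacetate, CCOC(=O)CP(=O)(OCC)OCC
Why: The phosphonate anion should add to the unhindered methyl ketone and not to the α-branched C8 ketone next to the quaternary C10, giving mainly the E-enoate (Horner–Wadsworth–Emmons olefination).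

Step 12
Reactants: 20 E-enoate ketone
Product: 21 6-methylidene analogue of 20 (C8=C17 alkene, ring stereocentres unchanged)
Conditions: Zn, CH2Br2, TiCl4 (reagent pre-formed in THF), CH2Cl2, 0 °C → rt
Reagents that add atoms: dibromomethane, BrCBr
Why: This non-basic reagent should methylenate the hindered ketone without touching C9, the enoate geometry or the esters (Takai–Lombardo methylenation).

Step 13
Reactants: 21 exocyclic alkene enoate
Product: 22 (2E)-allylic alcohol (CO2Et of 21 reduced to CH2OH, both tert-butyl esters kept)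
Conditions: i-Bu2AlH (2.3 equiv), CH2Cl2, −78 °C; aq. KNaC4H4O6
Reagents that add atoms: none
Why: The conjugated ethyl ester should be reduced to the allylic alcohol at −78 °C while the two tert-butyl esters, one of them α-quaternary, are left (ester reduction).

Step 14
Reactants: 22 allylic alcohol
Product: 24 diacid (22 with both tert-butyl esters replaced by CO2H), via tris(trimethylsilyl) derivative 23 (not isolated)
Conditions: Me3SiOTf, 2,6-lutidine, CH2Cl2, 0 °C → rt; then MeOH/H2O, pH 5 buffer
Reagents that add atoms: none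
Why: O-Silylation of each ester carbonyl and loss of 2-methylpropene give silyl esters without protic acid, so the exocyclic alkene and the allylic alcohol (held as its silyl ether) should not ionise, and aqueous work-up frees the diacid (silyl triflate de-tert-butylation).

Step 15
Reactants: 24 diacid
Product: 25 iodolactone (lactone C2(=O)–O–C8, C8 bearing CH2I, C3 acid free)
Conditions: I2, NaHCO3, MeCN, 0 °C → rt, dark
Reagents that add atoms: iodine, II
Why: The C2 carboxylate on the C10 arm attacks the tertiary carbon C8 of the iodonium ion in a 6-exo Markovnikov closure that is possible only from the face of that arm, which fixes C8 with oxygen cis to C1, whereas the C3 carboxylate would need a seven-membered ring (iodolactonisation).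

Step 16
Reactants: 25 iodolactone
Product: 26 2-[(1S,5R,6S,9S)-9-[(3E)-5-hydroxy-3-methylpent-3-en-1-yl]-1,5-dimethyl-3-oxo-2-oxabicyclo[3.3.1]nonan-6-yl]-2-methylpropanoic acid
Conditions: Bu3SnH, AIBN (cat.), toluene, 80 °C
Reagents that add atoms: none
Why: Hydrogen transfer from the tin hydride to the primary radical should be much faster than acyloxy shift or cyclisation, turning CH2I into the C8 methyl group (radical deiodination).

Step 17
Reactants: 26 lactone acid
Product: 27 phenacyl ester of 26 (C3 carboxyl as CO2CH2COPh)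
Conditions: PhCOCH2Br, KHCO3, DMF, rt
Reagents that add atoms: 2-bromoacetophenone, O=C(CBr)c1ccccc1
Why: O-Alkylation of the carboxylate does not depend on hindrance at the acyl carbon and masks the acid for the titanium and phosphine steps that follow (carboxylate alkylation).

Step 18
Reactants: 27 phenacyl ester
Product: 28 epoxy alcohol (side chain 2-[(2R,3R)-3-(hydroxymethyl)-2-methyloxiran-2-yl]ethyl, that is 13R,14R)
Conditions: Ti(Oi-Pr)4, D-(−)-diethyl tartrate, t-BuOOH, 4 Å MS, CH2Cl2, −20 °C
Reagents that add atoms: tert-butyl hydroperoxide, CC(C)(C)OO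
Why: With D-(−)-tartrate the reagent should deliver oxygen to the face of the E-allylic alcohol that gives the (13R,14R)-epoxide, the mirror image of the L-(+)-tartrate/geraniol outcome and independent of the remote ring centres (Sharpless asymmetric epoxidation).

Step 19
Reactants: 28 epoxy alcohol
Product: 29 epoxy iodide (CH2OH of 28 replaced by CH2I)
Conditions: I2, PPh3, imidazole, CH2Cl2, 0 °C
Reagents that add atoms: iodine, II
Why: The primary alcohol is substituted under near-neutral conditions that leave the trisubstituted epoxide intact (Appel reaction).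

Step 20
Reactants: 29 epoxy iodide
Product: 30 2-[(1S,5R,6S,9S)-9-[(3R)-3-hydroxy-3-methylpent-4-en-1-yl]-1,5-dimethyl-3-oxo-2-oxabicyclo[3.3.1]nonan-6-yl]-2-methylpropanoic acid (target)
Conditions: Zn, AcOH, EtOH, 0 °C → rt
Reagents that add atoms: none
Why: Zinc reduces the C15–I bond and the epoxide opens by β-elimination, which moves the oxygen to C13 with its configuration unchanged and creates the vinyl group, while the same reagent cleaves the phenacyl ester to free the C3 acid (reductive epoxide opening and phenacyl ester cleavage).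

**Compound list**

1 | tert-butyl 2-methylpropanoate | CC(C)C(=O)OC(C)(C)C | starting material
2 | lithium enolate of 1 (not isolated) | CC(C)=C([O-])OC(C)(C)C.[Li+] | intermediate
3 | 1-tert-butoxy-2-methyl-1-(trimethylsilyloxy)prop-1-ene | CC(C)=C(OC(C)(C)C)O[Si](C)(C)C | intermediate
4 | 5,6-dihydro-2H-pyran-2-one | O=C1C=CCCO1 | starting material
5 | tert-butyl 2-methyl-2-[(4S)-6-(trimethylsilyloxy)-3,4-dihydro-2H-pyran-4-yl]propanoate (not isolated) | C[Si](C)(C)OC1=C[C@@H](C(C)(C)C(=O)OC(C)(C)C)CCO1 | intermediate
6 | tert-butyl 2-methyl-2-[(4S)-2-oxooxan-4-yl]propanoate | O=C1C[C@@H](C(C)(C)C(=O)OC(C)(C)C)CCO1 | intermediate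
7 | lithium enolate of 6 (not isolated) | [Li+].[O-]C1=C[C@@H](C(C)(C)C(=O)OC(C)(C)C)CCO1 | intermediate
8 | tert-butyl 2-methyl-2-[(3R,4S)-3-methyl-2-oxooxan-4-yl]propanoate (3,4-trans) | O=C1[C@H](C)[C@@H](C(C)(C)C(=O)OC(C)(C)C)CCO1 | intermediate
9 | lithium enolate of 8 (not isolated) | [Li+].[O-]C1=C(C)[C@@H](C(C)(C)C(=O)OC(C)(C)C)CCO1 | intermediate
10 | tert-butyl 2-[(3R,4R)-3-(2-tert-butoxy-2-oxoethyl)-3-methyl-2-oxooxan-4-yl]-2-methylpropanoate (acetate arm trans to the C4 side chain) | O=C1[C@](C)(CC(=O)OC(C)(C)C)[C@@H](C(C)(C)C(=O)OC(C)(C)C)CCO1 | intermediate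
11 | lactol of 10 (2-hydroxyoxane, both C2 epimers, other centres as in 10) | OC1[C@](C)(CC(=O)OC(C)(C)C)[C@@H](C(C)(C)C(=O)OC(C)(C)C)CCO1 | intermediate
12 | di-tert-butyl (3S,4S)-3-ethenyl-4-(2-hydroxyethyl)-3,5,5-trimethylhexanedioate | OCC[C@H](C(C)(C)C(=O)OC(C)(C)C)[C@@](C)(CC(=O)OC(C)(C)C)C=C | intermediate
13 | di-tert-butyl (3S,4S)-3-ethenyl-4-(2-iodoethyl)-3,5,5-trimethylhexanedioate | ICC[C@H](C(C)(C)C(=O)OC(C)(C)C)[C@@](C)(CC(=O)OC(C)(C)C)C=C | intermediate
14 | di-tert-butyl (3S,4S)-4-(but-3-yn-1-yl)-3-ethenyl-3,5,5-trimethylhexanedioate | C#CCC[C@H](C(C)(C)C(=O)OC(C)(C)C)[C@@](C)(CC(=O)OC(C)(C)C)C=C | intermediate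
15 | di-tert-butyl (3S,4S)-3-ethenyl-3,5,5-trimethyl-4-(5-oxohex-3-yn-1-yl)hexanedioate (ynone, not isolated) | CC(=O)C#CCC[C@H](C(C)(C)C(=O)OC(C)(C)C)[C@@](C)(CC(=O)OC(C)(C)C)C=C | intermediate
16 | di-tert-butyl (3S,4S)-3-ethenyl-3,5,5-trimethyl-4-[(3E)-5-oxo-3-(pyrrolidin-1-yl)hex-3-en-1-yl]hexanedioate (enaminone, not isolated) | CC(=O)/C=C(/N1CCCC1)CC[C@H](C(C)(C)C(=O)OC(C)(C)C)[C@@](C)(CC(=O)OC(C)(C)C)C=C | intermediate
17 | di-tert-butyl (3S,4S)-4-(3,5-dioxohexyl)-3-ethenyl-3,5,5-trimethylhexanedioate (key-step precursor, largely enolised) | CC(=O)CC(=O)CC[C@H](C(C)(C)C(=O)OC(C)(C)C)[C@@](C)(CC(=O)OC(C)(C)C)C=C | intermediate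
18 | cis-fused cyclobutanol photoadduct (bicyclo[4.2.0]octane: OH on C8, acetyl on C12, C12 epimers; drawn as the C9 epimer that leads directly to 19; not isolated) | CC(=O)C1C[C@H]2[C@](C)(CC(=O)OC(C)(C)C)[C@@H](C(C)(C)C(=O)OC(C)(C)C)CC[C@@]12O | intermediate
19 | tert-butyl 2-[(1S,2R,3S)-2-(2-tert-butoxy-2-oxoethyl)-2-methyl-4-oxo-3-(3-oxobutyl)cyclohexyl]-2-methylpropanoate (ring-B C8 ketone; C9 chain, C10 methyl and C5 substituent cis) | CC(=O)CC[C@H]1[C@](C)(CC(=O)OC(C)(C)C)[C@@H](C(C)(C)C(=O)OC(C)(C)C)CCC1=O | intermediate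
20 | ethyl (2E)-5-[(1S,2R,3S)-2-(2-tert-butoxy-2-oxoethyl)-3-(1-tert-butoxy-2-methyl-1-oxopropan-2-yl)-2-methyl-6-oxocyclohexyl]-3-methylpent-2-enoate | CCOC(=O)/C=C(\C)CC[C@H]1[C@](C)(CC(=O)OC(C)(C)C)[C@@H](C(C)(C)C(=O)OC(C)(C)C)CCC1=O | intermediate
21 | 6-methylidene analogue of 20 (C8=C17 exocyclic alkene, ring centres unchanged) | CCOC(=O)/C=C(\C)CC[C@H]1[C@](C)(CC(=O)OC(C)(C)C)[C@@H](C(C)(C)C(=O)OC(C)(C)C)CCC1=C | intermediate
22 | (2E)-allylic alcohol: 21 with CO2Et reduced to CH2OH | OC/C=C(\C)CC[C@H]1[C@](C)(CC(=O)OC(C)(C)C)[C@@H](C(C)(C)C(=O)OC(C)(C)C)CCC1=C | intermediate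
23 | tris(trimethylsilyl) derivative of 24 (two silyl esters, one silyl ether; not isolated) | C[Si](C)(C)OC/C=C(\C)CC[C@H]1[C@](C)(CC(=O)O[Si](C)(C)C)[C@@H](C(C)(C)C(=O)O[Si](C)(C)C)CCC1=C | intermediate
24 | diacid: 22 with both tert-butyl esters replaced by CO2H | OC/C=C(\C)CC[C@H]1[C@](C)(CC(=O)O)[C@@H](C(C)(C)C(=O)O)CCC1=C | intermediate
25 | iodolactone: 1-(iodomethyl) analogue of 26, configured as 26 | OC/C=C(\C)CC[C@H]1[C@]2(C)CC(=O)O[C@@]1(CI)CC[C@@H]2C(C)(C)C(=O)O | intermediate
26 | 2-[(1S,5R,6S,9S)-9-[(3E)-5-hydroxy-3-methylpent-3-en-1-yl]-1,5-dimethyl-3-oxo-2-oxabicyclo[3.3.1]nonan-6-yl]-2-methylpropanoic acid | OC/C=C(\C)CC[C@H]1[C@]2(C)CC(=O)O[C@@]1(C)CC[C@@H]2C(C)(C)C(=O)O | intermediate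
27 | phenacyl (2-oxo-2-phenylethyl) ester of 26 | OC/C=C(\C)CC[C@H]1[C@]2(C)CC(=O)O[C@@]1(C)CC[C@@H]2C(C)(C)C(=O)OCC(=O)c3ccccc3 | intermediate
28 | epoxy alcohol: 27 with the side chain 2-[(2R,3R)-3-(hydroxymethyl)-2-methyloxiran-2-yl]ethyl | OC[C@H]3O[C@]3(C)CC[C@H]1[C@]2(C)CC(=O)O[C@@]1(C)CC[C@@H]2C(C)(C)C(=O)OCC(=O)c4ccccc4 | intermediate
29 | epoxy iodide: 28 with CH2OH replaced by CH2I | IC[C@H]3O[C@]3(C)CC[C@H]1[C@]2(C)CC(=O)O[C@@]1(C)CC[C@@H]2C(C)(C)C(=O)OCC(=O)c4ccccc4 | intermediate
30 | 2-[(1S,5R,6S,9S)-9-[(3R)-3-hydroxy-3-methylpent-4-en-1-yl]-1,5-dimethyl-3-oxo-2-oxabicyclo[3.3.1]nonan-6-yl]-2-methylpropanoic acid (CNP0198729.3) | C=C[C@](C)(O)CC[C@H]1[C@]2(C)CC(=O)O[C@@]1(C)CC[C@@H]2C(C)(C)C(=O)O | target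

**Summary**

Total step count: 20. Longest linear sequence: 20 steps (1 → 30).

Steps most likely to fail:

1. Step 2 (proposed new method). The silylium catalyst may turn over poorly on the lactone or discriminate the two faces of C5 insufficiently. The fallback uses known chemistry, sets out from 3 and comes back at 6. Lewis-acid-promoted Mukaiyama–Michael addition of 3 to commercial dimethyl glutaconate (TiCl4, CH2Cl2, −78 °C) gives the triester F1. LiOH saponifies only the two unhindered methyl esters to the diacid F2, and Ac2O closes the prochiral anhydride F3. Cinchona-alkaloid-mediated methanolysis (quinidine, or quinine if the opposite sense is needed) desymmetrises F3 to the hemiester F4. BH3·SMe2 reduces the free acid to the hydroxy ester F5, which lactonises under a trace of acid to 6.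

2. Step 10 (key step). The hindered vinyl group on the quaternary C10 may add too slowly to the excited enol, so that photodecomposition competes; the 1,5-diketone may also undergo aldol ring closure during the C9 equilibration. The fallback sets out from 14 and comes back at 19. Step 9 is stopped before the acidic hydrolysis so that the enaminone 16 is isolated. Irradiation of this vinylogous amide (λ > 300 nm, MeCN) should form the same C8–C9 and C11–C12 bonds and give the aminocyclobutane F6. F6 fragments by retro-Mannich cleavage of C8–C12, and aqueous acid hydrolyses the resulting iminium/enamine to 19 (C9 then equilibrates as in step 10).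

3. Step 15. Ring B must leave its chair for the C10 arm to reach C8, so the cyclisation may be slow enough for the iodonium ion to revert or for iodine to attack the side-chain alkene. The fallback sets out from 24 and comes back at 26 without new intermediates. Hydrogen-atom-transfer hydrolactonisation with Co(salen), an N-fluoro-2,4,6-trimethylpyridinium salt and PhSiH3 delivers hydrogen to C17 and lets the C2 carboxylate capture the oxidised C8 centre. This forms the lactone and the C8 methyl group in one operation and removes the need for iodine and tin.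

Further compounds
F1 | step 2 | dimethyl 3-(1-tert-butoxy-2-methyl-1-oxopropan-2-yl)pentanedioate | COC(=O)CC(CC(=O)OC)C(C)(C)C(=O)OC(C)(C)C
F2 | step 2 | 3-(1-tert-butoxy-2-methyl-1-oxopropan-2-yl)pentanedioic acid | OC(=O)CC(CC(=O)O)C(C)(C)C(=O)OC(C)(C)C
F3 | step 2 | tert-butyl 2-(2,6-dioxooxan-4-yl)-2-methylpropanoate | O=C1CC(C(C)(C)C(=O)OC(C)(C)C)CC(=O)O1
F4 | step 2 | (3S)-3-(1-tert-butoxy-2-methyl-1-oxopropan-2-yl)-5-methoxy-5-oxopentanoic acid | COC(=O)C[C@@H](C(C)(C)C(=O)OC(C)(C)C)CC(=O)O
F5 | step 2 | methyl (3S)-3-(1-tert-butoxy-2-methyl-1-oxopropan-2-yl)-5-hydroxypentanoate | COC(=O)C[C@@H](C(C)(C)C(=O)OC(C)(C)C)CCO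
F6 | step 10 | aminocyclobutane photoadduct of 16 (pyrrolidin-1-yl in place of the hydroxyl of 18, C12 epimers) | CC(=O)C1C[C@H]2[C@](C)(CC(=O)OC(C)(C)C)[C@@H](C(C)(C)C(=O)OC(C)(C)C)CC[C@@]12N3CCCC3
F0 | step 15 | none | none
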